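The oxolane (ring A; O1; C2 with the dienyl chain; C3 with OH; C4 methylene; C5 with CH3) is read as a γ-lactone in disguise: O1–C5 as an acetate ester, C4 as a carbenoid carbon, C3–H as an ether-activated C–H bond. The route rests on the C3–C4 bond, made by enantioselective rhodium-carbenoid C–H insertion in the diazoacetate of achiral 1,3-bis(benzyloxy)propan-2-ol. That one operation closes ring A, desymmetrises the glycerol unit and sets C2 and C3. Methyllithium addition and ionic hydrogenation then set C5; Suzuki coupling of the derived (E)-alkenylboronate with an orsellinate-derived (E)-iodovinyl chloroisocoumarin completes the diene.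

Key step: step 2

Assumption: Rh2(4R-MPPIM)4 (dirhodium tetrakis[methyl (4R)-2-oxo-1-(3-phenylpropanoyl)imidazolidine-4-carboxylate], divalent rhodium) is taken to deliver the (4R,5R)-lactone 5; if the sense of induction is the opposite, the 4S catalyst is used and nothing else changes.

Remark: ring A locants (O1, C2, C3, C4, C5) always refer to the oxolane of the target; compound names use their own systematic numbering.

Step 1
Reactants: 1 1,3-bis(benzyloxy)propan-2-ol; 2 glyoxylic acid chloride p-toluenesulfonylhydrazone
Product: 4 1,3-bis(benzyloxy)propan-2-yl 2-diazoacetate, via tosylhydrazone ester 3 (not isolated)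
Conditions: PhNMe2, CH2Cl2, 0 °C; then Et3N, 0 °C to rt
Reagents that add atoms: none
Why: Acylation of the secondary alcohol by the acid chloride should give ester 3, from which triethylamine triggers a Bamford–Stevens-type loss of p-toluenesulfinate to unveil the diazoacetate; no stereocenter is formed.

Step 2
Reactants: 4 1,3-bis(benzyloxy)propan-2-yl 2-diazoacetate
Product: 5 (4R,5R)-4-(benzyloxy)-5-[(benzyloxy)methyl]oxolan-2-one
Conditions: Rh2(4R-MPPIM)4 (1 mol %), CH2Cl2, reflux, slow addition of 4
Reagents that add atoms: none
Why: The catalyst expels N2 from 4 to give an electrophilic rhodium carbenoid at C4, which should insert through a concerted three-centre transition state, with hydride-like donation from the C–H bond, into one C–H bond of a CH2OBn arm and so form C3–C4 directly. The closest known reaction type is the enantioselective intramolecular C–H insertion of alkyl diazoacetates to γ-lactones under chiral dirhodium carboxamidate catalysis, a class that includes 1,3-dialkoxypropan-2-yl esters. The oxolan-2-one ring is closed by 1,5-insertion, through a five-membered cyclic transition state made of the carbenoid carbon, the ester C=O carbon, O1, C2 and C3. C2 is fixed by the catalyst choosing one of the two enantiotopic CH2OBn arms of the achiral substrate, and C3 by its choice between the two diastereotopic hydrogens of that arm, which should place the benzyloxy group cis to the spectator arm. The step needs site selectivity (the ether-activated methylene C–H over the acyloxy-deactivated methine C–H that would give a β-lactone, over benzylic C–H through a seven-membered transition state, and over addition to the arenes) and cis diastereoselectivity; oxygen activation, the five-ring preference and the weakly electrophilic carboxamidate ligands should secure the former, the chiral ligand pocket the latter. Slow addition keeps the carbenoid from dimerising.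

Step 3
Reactants: 5 (4R,5R)-4-(benzyloxy)-5-[(benzyloxy)methyl]oxolan-2-one
Product: 6 (4R,5R)-4-(benzyloxy)-5-[(benzyloxy)methyl]-2-methyloxolan-2-ol (anomeric mixture)
Conditions: MeLi (1.1 equiv), THF, −78 °C; NH4Cl (aq) at −78 °C
Reagents that add atoms: methyllithium, [Li]C
Why: Addition of MeLi to the lactone carbonyl should give a lithium hemiketal alkoxide that is stable at −78 °C and therefore resists a second addition (lactone-to-lactol addition); the new anomeric centre is inconsequential and C2/C3 are untouched.

Step 4
Reactants: 6 (4R,5R)-4-(benzyloxy)-5-[(benzyloxy)methyl]-2-methyloxolan-2-ol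
Product: 7 (2R,3R,5R)-3-(benzyloxy)-2-[(benzyloxy)methyl]-5-methyloxolane
Conditions: Et3SiH, BF3·OEt2, CH2Cl2, −78 to −20 °C
Reagents that add atoms: none
Why: Ionic hydrogenation of the hemiketal: BF3 ionises it to the five-membered oxocarbenium ion, and by the inside-attack model (envelope with the benzyloxy group pseudoaxial) hydride should enter cis to that group, so the methyl group ends trans to both ring substituents (5R).

Step 5
Reactants: 7 (2R,3R,5R)-3-(benzyloxy)-2-[(benzyloxy)methyl]-5-methyloxolane
Product: 8 (2R,3R,5R)-2-(hydroxymethyl)-5-methyloxolan-3-ol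
Conditions: H2 (1 atm), Pd/C, EtOH, rt
Reagents that add atoms: none
Why: Hydrogenolysis should cleave both benzyl ethers while the saturated oxolane and its three stereocenters are unaffected.

Step 6
Reactants: 8 (2R,3R,5R)-2-(hydroxymethyl)-5-methyloxolan-3-ol
Product: 9 (2S,3R,5R)-3-hydroxy-5-methyloxolane-2-carbaldehyde
Conditions: TEMPO (10 mol %), PhI(OAc)2, CH2Cl2, rt; used crude
Reagents that add atoms: none
Why: Oxoammonium oxidation (TEMPO/PhI(OAc)2) is selective for the primary over the secondary alcohol and should stop at the aldehyde under these nearly neutral, anhydrous conditions, which also spare the α-stereocenter (the descriptor changes only through priorities).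

Step 7
Reactants: 9 (2S,3R,5R)-3-hydroxy-5-methyloxolane-2-carbaldehyde
Product: 10 (2R,3R,5R)-5-methyl-2-[(E)-2-(4,4,5,5-tetramethyl-1,3,2-dioxaborolan-2-yl)ethenyl]oxolan-3-ol
Conditions: CrCl2, LiI, Cl2CHBpin, THF, rt
Reagents that add atoms: 2-(dichloromethyl)-4,4,5,5-tetramethyl-1,3,2-dioxaborolane, ClC(Cl)B1OC(C)(C)C(C)(C)O1
Why: Takai–Utimoto boryl olefination: the gem-dichromium species formed from the in-situ diiodide adds to the aldehyde and eliminates to the (E)-alkenylboronate, and divalent chromium should tolerate the free hydroxyl.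

Step 8
Reactants: 11 methyl 2,4-dimethoxy-6-methylbenzoate
Product: 12 methyl 3-chloro-4,6-dimethoxy-2-methylbenzoate
Conditions: SO2Cl2 (1.05 equiv), CH2Cl2, 0 °C to rt
Reagents that add atoms: sulfuryl chloride, ClS(Cl)(=O)=O
Why: Electrophilic aromatic chlorination should occur at the free position flanked by the methyl and a methoxy group (para to the other methoxy group), since the position between the two methoxy groups is the more shielded one.

Step 9
Reactants: 12 methyl 3-chloro-4,6-dimethoxy-2-methylbenzoate; 13 methyl 2,2-dimethoxyacetate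
Product: 15 5-chloro-6,8-dimethoxy-1-oxo-1H-isochromene-3-carbaldehyde, via keto acetal ester 14 (not isolated)
Conditions: LiN(i-Pr)2 (2.2 equiv), THF, −78 °C; 13, −78 to 0 °C; then 3 M HCl, THF, 50 °C
Reagents that add atoms: water, O
Why: Lateral lithiation of the o-toluate gives a benzylic anion that is acylated by the ester (Claisen-type acylation, the second equivalent of base storing the ketone as its enolate), and aqueous acid should then effect enol lactonisation onto the neighbouring methyl ester together with acetal hydrolysis.

Step 10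
Reactants: 15 5-chloro-6,8-dimethoxy-1-oxo-1H-isochromene-3-carbaldehyde
Product: 16 5-chloro-3-[(E)-2-iodoethenyl]-6,8-dimethoxy-1H-isochromen-1-one
Conditions: CrCl2, CHI3, THF, 0 °C to rt
Reagents that add atoms: iodoform, IC(I)I
Why: Takai iodo-olefination of the conjugated aldehyde should give the (E)-vinyl iodide by elimination from the β-oxido chromium intermediate, with the enol lactone and aryl chloride inert to divalent chromium.

Step 11
Reactants: 16 5-chloro-3-[(E)-2-iodoethenyl]-6,8-dimethoxy-1H-isochromen-1-one
Product: 17 5-chloro-6,8-dihydroxy-3-[(E)-2-iodoethenyl]-1H-isochromen-1-one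
Conditions: BBr3 (5 equiv), CH2Cl2, −78 °C to rt; H2O
Reagents that add atoms: none
Why: BBr3 demethylation (bromide attack on the boron-activated O–CH3 groups) should free both phenols while the enol lactone and the vinyl iodide survive, so that no protecting group is carried into the sensitive dienyl oxolane.

Step 12
Reactants: 10 (2R,3R,5R)-5-methyl-2-[(E)-2-(4,4,5,5-tetramethyl-1,3,2-dioxaborolan-2-yl)ethenyl]oxolan-3-ol; 17 5-chloro-6,8-dihydroxy-3-[(E)-2-iodoethenyl]-1H-isochromen-1-one
Product: 18 5-chloro-6,8-dihydroxy-3-[(1E,3E)-4-[(2R,3R,5R)-3-hydroxy-5-methyloxolan-2-yl]buta-1,3-dien-1-yl]-1H-isochromen-1-one (CNP0086741.4)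
Conditions: Pd(dppf)Cl2 (5 mol %), K3PO4 (aq, 4 equiv), THF, degassed, rt to 40 °C; pH 4 buffer on work-up
Reagents that add atoms: none
Why: Suzuki–Miyaura coupling: oxidative addition of zerovalent palladium to the vinyl iodide (far faster than to the hindered aryl chloride), transmetalation of the alkenylboronate and reductive elimination all proceed with retention, so the (E,E)-diene should form directly from the unprotected partners.

Compound list
1 | 1,3-bis(benzyloxy)propan-2-ol | OC(COCc1ccccc1)COCc1ccccc1 | starting material
2 | glyoxylic acid chloride p-toluenesulfonylhydrazone, (2E)-2-(tosylhydrazinylidene)acetyl chloride | Cc1ccc(cc1)S(=O)(=O)N/N=C/C(=O)Cl | starting material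
3 | 1,3-bis(benzyloxy)propan-2-yl (2E)-2-(tosylhydrazinylidene)acetate | Cc1ccc(cc1)S(=O)(=O)N/N=C/C(=O)OC(COCc1ccccc1)COCc1ccccc1 | intermediate (not isolated)
4 | 1,3-bis(benzyloxy)propan-2-yl 2-diazoacetate | [N-]=[N+]=CC(=O)OC(COCc1ccccc1)COCc1ccccc1 | intermediate
5 | (4R,5R)-4-(benzyloxy)-5-[(benzyloxy)methyl]oxolan-2-one | O=C1C[C@@H](OCc2ccccc2)[C@@H](COCc2ccccc2)O1 | intermediate
6 | (4R,5R)-4-(benzyloxy)-5-[(benzyloxy)methyl]-2-methyloxolan-2-ol, anomeric mixture | CC1(O)C[C@@H](OCc2ccccc2)[C@@H](COCc2ccccc2)O1 | intermediate
7 | (2R,3R,5R)-3-(benzyloxy)-2-[(benzyloxy)methyl]-5-methyloxolane | C[C@@H]1C[C@@H](OCc2ccccc2)[C@@H](COCc2ccccc2)O1 | intermediate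
8 | (2R,3R,5R)-2-(hydroxymethyl)-5-methyloxolan-3-ol | C[C@@H]1C[C@@H](O)[C@@H](CO)O1 | intermediate
9 | (2S,3R,5R)-3-hydroxy-5-methyloxolane-2-carbaldehyde | C[C@@H]1C[C@@H](O)[C@@H](C=O)O1 | intermediate
10 | (2R,3R,5R)-5-methyl-2-[(E)-2-(4,4,5,5-tetramethyl-1,3,2-dioxaborolan-2-yl)ethenyl]oxolan-3-ol | C[C@@H]1C[C@@H](O)[C@@H](/C=C/B2OC(C)(C)C(C)(C)O2)O1 | intermediate
11 | methyl 2,4-dimethoxy-6-methylbenzoate | COC(=O)c1c(C)cc(OC)cc1OC | starting material
12 | methyl 3-chloro-4,6-dimethoxy-2-methylbenzoate | COC(=O)c1c(C)c(Cl)c(OC)cc1OC | intermediate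
13 | methyl 2,2-dimethoxyacetate | COC(OC)C(=O)OC | starting material
14 | methyl 3-chloro-2-(3,3-dimethoxy-2-oxopropyl)-4,6-dimethoxybenzoate | COC(=O)c1c(CC(=O)C(OC)OC)c(Cl)c(OC)cc1OC | intermediate (not isolated)
15 | 5-chloro-6,8-dimethoxy-1-oxo-1H-isochromene-3-carbaldehyde | O=Cc1cc2c(Cl)c(OC)cc(OC)c2c(=O)o1 | intermediate
16 | 5-chloro-3-[(E)-2-iodoethenyl]-6,8-dimethoxy-1H-isochromen-1-one | I/C=C/c1cc2c(Cl)c(OC)cc(OC)c2c(=O)o1 | intermediate
17 | 5-chloro-6,8-dihydroxy-3-[(E)-2-iodoethenyl]-1H-isochromen-1-one | I/C=C/c1cc2c(Cl)c(O)cc(O)c2c(=O)o1 | intermediate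
18 | 5-chloro-6,8-dihydroxy-3-[(1E,3E)-4-[(2R,3R,5R)-3-hydroxy-5-methyloxolan-2-yl]buta-1,3-dien-1-yl]-1H-isochromen-1-one | C[C@@H]1C[C@@H](O)[C@@H](/C=C/C=C/c2cc3c(Cl)c(O)cc(O)c3c(=O)o2)O1 | target

Total step count: 12. Longest linear sequence: 8 (steps 1 to 7, then step 12).

Steps most likely to fail

Step 2. The conformationally free carbenoid may discriminate poorly between the two diastereotopic hydrogens of the reacting arm (cis/trans leakage), or be diverted to carbene dimer. The fallback uses a temporary ring. It sets out from acid chloride 2, which under the step 1 conditions is esterified with commercial cis-2-phenyl-1,3-dioxan-5-ol (O[C@H]1CO[C@@H](c2ccccc2)OC1) in place of 1. This gives, through the tosylhydrazone ester F1, cis-2-phenyl-1,3-dioxan-5-yl 2-diazoacetate F2. Its ester is held axial, so only the two enantiotopic equatorial C–H bonds beside it are within reach. Chiral Rh2(MPPIM)4 (the enantiomer that forms the drawn lactone from F2) should therefore give only the cis-fused 3,5-O-benzylidene-2-deoxy-D-xylono-1,4-lactone F3. Hydrogenolysis (H2, Pd(OH)2/C, EtOAc) gives 2-deoxy-D-xylono-1,4-lactone F4, and acid-catalysed benzylation (benzyl 2,2,2-trichloroacetimidate, TfOH cat., CH2Cl2) comes back to the route at lactone 5.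

Step 4. Facial selectivity of hydride delivery to the oxocarbenium ion may be eroded, because the side chain at C2 lies on the face that the inside-attack preference requires; the ion may also be lost to the enol ether. The fallback replaces oxocarbenium reduction by a stereospecific SN2 ring closure. It sets out from hemiketal 6, whose open hydroxy-ketone tautomer is reduced under reagent control (Corey–Bakshi–Shibata reduction, (R)-Me-oxazaborolidine, BH3·SMe2) to (2S,4R,5R)-4,6-bis(benzyloxy)hexane-2,5-diol F5. Selective sulfonylation of the less hindered methyl carbinol (TsCl, pyridine, 0 °C) gives (2S,4R,5R)-4,6-bis(benzyloxy)-5-hydroxyhexan-2-yl 4-methylbenzenesulfonate F6. NaH in THF then closes the oxolane with inversion at the methyl-bearing carbon, coming back to the route at 7.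

Step 7. The free hydroxyl may sequester or protonate the gem-dichromium reagent, and the crude hydroxy aldehyde may hydrate, oligomerise or epimerise at its α-carbon before olefination. The fallback replaces the chromium olefination by alkyne hydrometalation. It sets out from aldehyde 9, which is homologated by the Ohira–Bestmann reaction (dimethyl (1-diazo-2-oxopropyl)phosphonate, K2CO3, MeOH, 0 °C) to (2R,3R,5R)-2-ethynyl-5-methyloxolan-3-ol F7. Hydroboration with pinacolborane catalysed by Cp2Zr(H)Cl (excess borane to cover the hydroxyl, Et3N, CH2Cl2; syn addition with boron at the terminus) comes back to the route at boronate 10.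

Further compounds
F1 | step 2 | cis-2-phenyl-1,3-dioxan-5-yl (2E)-2-(tosylhydrazinylidene)acetate | Cc1ccc(cc1)S(=O)(=O)N/N=C/C(=O)O[C@H]1CO[C@@H](c2ccccc2)OC1
F2 | step 2 | cis-2-phenyl-1,3-dioxan-5-yl 2-diazoacetate | [N-]=[N+]=CC(=O)O[C@H]1CO[C@@H](c2ccccc2)OC1
F3 | step 2 | 3,5-O-benzylidene-2-deoxy-D-xylono-1,4-lactone (cis-fused, phenyl equatorial) | O=C1C[C@H]2O[C@@H](c3ccccc3)OC[C@H]2O1
F4 | step 2 | 2-deoxy-D-xylono-1,4-lactone, (4R,5R)-4-hydroxy-5-(hydroxymethyl)oxolan-2-one | O=C1C[C@@H](O)[C@@H](CO)O1
F5 | step 4 | (2S,4R,5R)-4,6-bis(benzyloxy)hexane-2,5-diol | C[C@H](O)C[C@@H](OCc1ccccc1)[C@H](O)COCc1ccccc1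
F6 | step 4 | (2S,4R,5R)-4,6-bis(benzyloxy)-5-hydroxyhexan-2-yl 4-methylbenzenesulfonate | C[C@H](OS(=O)(=O)c1ccc(C)cc1)C[C@@H](OCc1ccccc1)[C@H](O)COCc1ccccc1
F7 | step 7 | (2R,3R,5R)-2-ethynyl-5-methyloxolan-3-ol | C[C@@H]1C[C@@H](O)[C@@H](C#C)O1
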